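Ring C is dismantled at three bonds, O1–C8a, C4–C4a and O1–C2. This turns ring A into a 3,5-dialkoxybenzyne and leaves ring B attached to a C2–C3–C4 unit, a 2-aryl-3-methoxyacrylic acid. The feature exploited is that C8a (bearing O1) and C4a (bearing the C4 carbonyl) are neighbours in ring A, with the C5 oxygen next to C4a to polarise the aryne. In one operation the carboxylate oxygen binds C8a, the acyl group migrates to C4a, and the liberated phenoxide displaces methoxide at C2. The precursor acid carries its phenol and tertiary alcohol as benzyl ethers, inert to fluoride, so a single hydrogenolysis ends the route.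

Key step: step 12

Remark: 3,5-bis(benzyloxy)phenol is taken as a catalogue compound. The target has no stereocentre, so only the alkene geometry of the acrylate units has to be tracked, and it vanishes when ring C closes.

Step 1
Reactants: 1 3,5-bis(benzyloxy)phenol
Product: 2 3,5-bis(benzyloxy)-2-bromophenol
Conditions: NBS (1.0 equiv), CH2Cl2, −78 °C to rt
Reagents that add atoms: N-bromosuccinimide, O=C1CCC(=O)N1Br
Why: Electrophilic aromatic bromination, in which NBS in a non-polar solvent at low temperature is guided by hydrogen bonding to the free hydroxyl and should enter ortho to it rather than between the two benzyloxy groups, while one equivalent avoids a second bromination.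

Step 2
Reactants: 2 3,5-bis(benzyloxy)-2-bromophenol
Product: 5 3,5-bis(benzyloxy)-2-(trimethylsilyl)phenyl trifluoromethanesulfonate, via silyl ether 3 (not isolated), via lithium silylphenoxide 4 (not isolated)
Conditions: HMDS, THF, 70 °C, then evaporation; n-BuLi, THF, −78 °C; Tf2O, −78 °C to rt
Reagents that add atoms: hexamethyldisilazane, C[Si](C)(C)N[Si](C)(C)C; trifluoromethanesulfonic anhydride, O=S(=O)(OS(=O)(=O)C(F)(F)F)C(F)(F)F
Why: O-silylation, bromine–lithium exchange and retro-Brook rearrangement (1,3 O-to-C silyl shift) move silicon onto the carbon that held bromine, and Tf2O sulfonylates the phenoxide 4 so released, which is the standard entry to 2-silylaryl triflate aryne precursors and is fast enough at −78 °C to spare the benzylic C–H bonds.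

Step 3
Reactants: 6 methyl (E)-3-methoxyacrylate
Product: 8 methyl (Z)-2-iodo-3-methoxyacrylate, via iodoacetate adduct 7 (not isolated)
Conditions: NIS, AcOH, CH2Cl2, rt; then Et3N, rt
Reagents that add atoms: N-iodosuccinimide, O=C1CCC(=O)N1I
Why: Vinylic iodination by addition–elimination, in which iodoacetoxylation of the electron-rich enol ether places iodine on the α-carbon and E2 loss of acetic acid from 7 should restore the push–pull alkene as the Z iodide, with methoxy still trans to the ester.

Step 4
Reactants: 9 2-methylbut-3-en-2-ol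
Product: 11 tert-butyl (2-methylbut-3-en-2-yl) carbonate, via lithium alkoxide 10 (not isolated)
Conditions: n-BuLi, THF, 0 °C; Boc2O, 0 °C to rt
Reagents that add atoms: di-tert-butyl dicarbonate, CC(C)(C)OC(=O)OC(=O)OC(C)(C)C
Why: Mixed carbonate formation by acylation of the preformed alkoxide 10, which works where amine-catalysed acylation of a tertiary allylic alcohol would be slow.

Step 5
Reactants: 12 3,4-dimethoxyphenol
Product: 13 2-bromo-4,5-dimethoxyphenol
Conditions: NBS (1.0 equiv), CH2Cl2, 0 °C
Reagents that add atoms: N-bromosuccinimide, O=C1CCC(=O)N1Br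
Why: Electrophilic aromatic bromination at the most activated and least hindered carbon (ortho to OH, para to the 3-methoxy group), which both blocks this ortho position for the later Claisen step and provides the handle for C1'.

Step 6
Reactants: 13 2-bromo-4,5-dimethoxyphenol; 11 tert-butyl (2-methylbut-3-en-2-yl) carbonate
Product: 14 1-bromo-4,5-dimethoxy-2-[(2-methylbut-3-en-2-yl)oxy]benzene
Conditions: Pd(PPh3)4 (5 mol%), THF, 0 °C
Reagents that add atoms: none
Why: Tsuji–Trost O-allylation, in which zerovalent palladium ionises the tertiary allylic carbonate, the alkoxide formed deprotonates the phenol, and under kinetic control at 0 °C the phenoxide should attack the more substituted allyl terminus, while the electron-rich C–Br bond is inert to Pd(PPh3)4 at this temperature.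

Step 7
Reactants: 14 1-bromo-4,5-dimethoxy-2-[(2-methylbut-3-en-2-yl)oxy]benzene
Product: 16 6-bromo-3,4-dimethoxy-2-(3-methylbut-2-en-1-yl)phenol, via dienone 15 (not isolated)
Conditions: DMF, 120 °C
Reagents that add atoms: none
Why: Aromatic Claisen rearrangement, whose [3,3]-sigmatropic shift can end productively only at the one ortho carbon that bears hydrogen (bromine blocks the other), so dienone 15 tautomerises to the phenol with a normal prenyl group between OH and OMe, and the gem-dimethyl ether rearranges at a moderate temperature.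

Step 8
Reactants: 16 6-bromo-3,4-dimethoxy-2-(3-methylbut-2-en-1-yl)phenol
Product: 17 2-(benzyloxy)-1-bromo-4,5-dimethoxy-3-(3-methylbut-2-en-1-yl)benzene
Conditions: BnBr, K2CO3, DMF, rt
Reagents that add atoms: benzyl bromide, BrCc1ccccc1
Why: Williamson ether synthesis, routine even for a 2,6-disubstituted phenol in a dipolar aprotic solvent and harmless to the alkene and the aryl bromide.

Step 9
Reactants: 17 2-(benzyloxy)-1-bromo-4,5-dimethoxy-3-(3-methylbut-2-en-1-yl)benzene
Product: 19 2-(benzyloxy)-3-[3-(benzyloxy)-3-methylbutyl]-1-bromo-4,5-dimethoxybenzene, via organomercury acetate 18 (not isolated)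
Conditions: Hg(OAc)2 (1.1 equiv), BnOH/THF, rt; then aq NaOH, NaBH4, 0 °C
Reagents that add atoms: benzyl alcohol, OCc1ccccc1
Why: Alkoxymercuration–demercuration, in which benzyl alcohol opens the mercurinium ion of the trisubstituted alkene at the tertiary carbon (Markovnikov) and NaBH4 replaces mercury by hydrogen, so oxygenation and protection of the side chain are merged in one step without touching C–Br or the aryl ethers.

Step 10
Reactants: 19 2-(benzyloxy)-3-[3-(benzyloxy)-3-methylbutyl]-1-bromo-4,5-dimethoxybenzene; 8 methyl (Z)-2-iodo-3-methoxyacrylate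
Product: 22 methyl (E)-2-{2-(benzyloxy)-3-[3-(benzyloxy)-3-methylbutyl]-4,5-dimethoxyphenyl}-3-methoxyacrylate, via aryllithium 20 (not isolated), via arylzinc chloride 21 (not isolated)
Conditions: n-BuLi, THF, −78 °C; ZnCl2 (THF), −78 °C to rt; 8, Pd(PPh3)4 (5 mol%), THF, 50 °C
Reagents that add atoms: none
Why: Bromine–lithium exchange at −78 °C (faster than benzylic deprotonation), transmetalation to zinc and Negishi coupling with the alkenyl iodide, which tolerates the ester and keeps the alkene geometry, so the Z iodide becomes the E acrylate only through the change in CIP priorities.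

Step 11
Reactants: 22 methyl (E)-2-{2-(benzyloxy)-3-[3-(benzyloxy)-3-methylbutyl]-4,5-dimethoxyphenyl}-3-methoxyacrylate
Product: 24 (E)-2-{2-(benzyloxy)-3-[3-(benzyloxy)-3-methylbutyl]-4,5-dimethoxyphenyl}-3-methoxyacrylic acid, via lithium carboxylate 23 (not isolated)
Conditions: LiOH·H2O, THF/MeOH/H2O, 40 °C; then 1 M HCl to pH 4, 0 °C
Reagents that add atoms: lithium hydroxide, [Li+].[OH-]
Why: Saponification, in which hydroxide attacks the ester carbonyl, the charge of carboxylate 23 shields the β-carbon from further attack, and cold acidification to pH 4 spares the enol ether and the tertiary benzyl ether.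

Step 12
Reactants: 24 (E)-2-{2-(benzyloxy)-3-[3-(benzyloxy)-3-methylbutyl]-4,5-dimethoxyphenyl}-3-methoxyacrylic acid; 5 3,5-bis(benzyloxy)-2-(trimethylsilyl)phenyl trifluoromethanesulfonate
Product: 28 5,7-bis(benzyloxy)-3-{2-(benzyloxy)-3-[3-(benzyloxy)-3-methylbutyl]-4,5-dimethoxyphenyl}-4H-chromen-4-one, via cesium carboxylate 25 (not isolated), via aryne 26 (not isolated), via cesium phenoxide 27 (not isolated)
Conditions: CsF (5 equiv), 5 (2 equiv), THF (0.02 M), sealed vessel, 125 °C
Reagents that add atoms: none
Why: Proposed new method: Fluoride removes the silyl group of 5 and triflate departs to give aryne 26, carboxylate 25 adds through oxygen to the aryne carbon that becomes C8a, and the aryl anion left at C4a attacks the adjacent ester carbonyl through a strained four-membered alkoxide whose opening moves the acyl group from O to C and releases phenoxide 27. The closest known reaction type is the CsF-mediated insertion of arynes into the C–O bond of carboxylic acids in hot THF, which gives 2-hydroxyaryl ketones and, with alkenoic or alkynoic acids, runs on to chroman-4-ones or flavones; a β-methoxyacrylic acid, where conjugate addition is followed by loss of methoxide to give a chromone directly, has not been shown. Ring C closes by 6-endo-trig attack of O1 on C2 of the vinylogous ester and β-elimination of methoxide, and either alkene geometry can react because the enolate intermediate rotates freely. No stereocentre is created. The step needs aryne regioselectivity, which the benzyloxy group flanking the triple bond (the future C5 oxygen) secures by distorting the aryne so that the nucleophile enters at the distal carbon and the charge develops beside the electron-withdrawing C–O bond. Heat and high dilution favour the unimolecular acyl shift over protonation of the aryl anion, the substrate holds no silyl ether for fluoride to attack, and the excess of 5 covers aryne lost to the methanol released.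

Step 13
Reactants: 28 5,7-bis(benzyloxy)-3-{2-(benzyloxy)-3-[3-(benzyloxy)-3-methylbutyl]-4,5-dimethoxyphenyl}-4H-chromen-4-one
Product: 29 5,7-dihydroxy-3-[2-hydroxy-3-(3-hydroxy-3-methylbutyl)-4,5-dimethoxyphenyl]-4H-chromen-4-one (CNP0192638.0)
Conditions: H2 (1 atm), 10% Pd/C, THF/MeOH, rt, stopped when the benzyl ethers are consumed
Reagents that add atoms: none
Why: Catalytic hydrogenolysis of all four benzylic C–O bonds under neutral conditions, which avoids the acid that would cyclise the tertiary alcohol onto the 2'-hydroxyl to a chroman, while the trisubstituted, vinylogous-ester C2–C3 double bond of the isoflavone should be reduced much more slowly.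

Compound list
1 | 3,5-bis(benzyloxy)phenol | Oc1cc(OCc2ccccc2)cc(OCc2ccccc2)c1 | starting material
2 | 3,5-bis(benzyloxy)-2-bromophenol | Oc1cc(OCc2ccccc2)cc(OCc2ccccc2)c1Br | intermediate
3 | [3,5-bis(benzyloxy)-2-bromophenoxy]trimethylsilane | C[Si](C)(C)Oc1cc(OCc2ccccc2)cc(OCc2ccccc2)c1Br | intermediate
4 | lithium 3,5-bis(benzyloxy)-2-(trimethylsilyl)phenoxide | [Li+].[O-]c1cc(OCc2ccccc2)cc(OCc2ccccc2)c1[Si](C)(C)C | intermediate
5 | 3,5-bis(benzyloxy)-2-(trimethylsilyl)phenyl trifluoromethanesulfonate | C[Si](C)(C)c1c(OCc2ccccc2)cc(OCc2ccccc2)cc1OS(=O)(=O)C(F)(F)F | intermediate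
6 | methyl (E)-3-methoxyacrylate | CO/C=C/C(=O)OC | starting material
7 | methyl 3-acetoxy-2-iodo-3-methoxypropanoate (mixture of diastereomers) | COC(OC(C)=O)C(I)C(=O)OC | intermediate
8 | methyl (Z)-2-iodo-3-methoxyacrylate | CO/C=C(\I)C(=O)OC | intermediate
9 | 2-methylbut-3-en-2-ol | C=CC(C)(C)O | starting material
10 | lithium 2-methylbut-3-en-2-olate | [Li+].[O-]C(C)(C)C=C | intermediate
11 | tert-butyl (2-methylbut-3-en-2-yl) carbonate | C=CC(C)(C)OC(=O)OC(C)(C)C | intermediate
12 | 3,4-dimethoxyphenol | COc1ccc(O)cc1OC | starting material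
13 | 2-bromo-4,5-dimethoxyphenol | COc1cc(O)c(Br)cc1OC | intermediate
14 | 1-bromo-4,5-dimethoxy-2-[(2-methylbut-3-en-2-yl)oxy]benzene | COc1cc(OC(C)(C)C=C)c(Br)cc1OC | intermediate
15 | 2-bromo-4,5-dimethoxy-6-(3-methylbut-2-en-1-yl)cyclohexa-2,4-dien-1-one (racemic) | O=C1C(Br)=CC(OC)=C(OC)C1CC=C(C)C | intermediate
16 | 6-bromo-3,4-dimethoxy-2-(3-methylbut-2-en-1-yl)phenol | COc1cc(Br)c(O)c(CC=C(C)C)c1OC | intermediate
17 | 2-(benzyloxy)-1-bromo-4,5-dimethoxy-3-(3-methylbut-2-en-1-yl)benzene | COc1cc(Br)c(OCc2ccccc2)c(CC=C(C)C)c1OC | intermediate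
18 | {1-[2-(benzyloxy)-3-bromo-5,6-dimethoxyphenyl]-3-(benzyloxy)-3-methylbutan-2-yl}mercury acetate (racemic) | COc1cc(Br)c(OCc2ccccc2)c(CC([Hg]OC(C)=O)C(C)(C)OCc2ccccc2)c1OC | intermediate
19 | 2-(benzyloxy)-3-[3-(benzyloxy)-3-methylbutyl]-1-bromo-4,5-dimethoxybenzene | COc1cc(Br)c(OCc2ccccc2)c(CCC(C)(C)OCc2ccccc2)c1OC | intermediate
20 | {2-(benzyloxy)-3-[3-(benzyloxy)-3-methylbutyl]-4,5-dimethoxyphenyl}lithium | [Li]c1cc(OC)c(OC)c(CCC(C)(C)OCc2ccccc2)c1OCc1ccccc1 | intermediate
21 | {2-(benzyloxy)-3-[3-(benzyloxy)-3-methylbutyl]-4,5-dimethoxyphenyl}zinc chloride | Cl[Zn]c1cc(OC)c(OC)c(CCC(C)(C)OCc2ccccc2)c1OCc1ccccc1 | intermediate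
22 | methyl (E)-2-{2-(benzyloxy)-3-[3-(benzyloxy)-3-methylbutyl]-4,5-dimethoxyphenyl}-3-methoxyacrylate | CO/C=C(/C(=O)OC)c1cc(OC)c(OC)c(CCC(C)(C)OCc2ccccc2)c1OCc1ccccc1 | intermediate
23 | lithium (E)-2-{2-(benzyloxy)-3-[3-(benzyloxy)-3-methylbutyl]-4,5-dimethoxyphenyl}-3-methoxyacrylate | [Li+].CO/C=C(/C(=O)[O-])c1cc(OC)c(OC)c(CCC(C)(C)OCc2ccccc2)c1OCc1ccccc1 | intermediate
24 | (E)-2-{2-(benzyloxy)-3-[3-(benzyloxy)-3-methylbutyl]-4,5-dimethoxyphenyl}-3-methoxyacrylic acid | CO/C=C(/C(=O)O)c1cc(OC)c(OC)c(CCC(C)(C)OCc2ccccc2)c1OCc1ccccc1 | intermediate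
25 | cesium (E)-2-{2-(benzyloxy)-3-[3-(benzyloxy)-3-methylbutyl]-4,5-dimethoxyphenyl}-3-methoxyacrylate | [Cs+].CO/C=C(/C(=O)[O-])c1cc(OC)c(OC)c(CCC(C)(C)OCc2ccccc2)c1OCc1ccccc1 | intermediate
26 | 3,5-bis(benzyloxy)-1,2-didehydrobenzene | C1#CC(OCc2ccccc2)=CC(OCc2ccccc2)=C1 | intermediate
27 | cesium 3,5-bis(benzyloxy)-2-[(E)-2-{2-(benzyloxy)-3-[3-(benzyloxy)-3-methylbutyl]-4,5-dimethoxyphenyl}-3-methoxyacryloyl]phenoxide | [Cs+].CO/C=C(/C(=O)c1c([O-])cc(OCc2ccccc2)cc1OCc1ccccc1)c1cc(OC)c(OC)c(CCC(C)(C)OCc2ccccc2)c1OCc1ccccc1 | intermediate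
28 | 5,7-bis(benzyloxy)-3-{2-(benzyloxy)-3-[3-(benzyloxy)-3-methylbutyl]-4,5-dimethoxyphenyl}-4H-chromen-4-one | COc1cc(-c2coc3cc(OCc4ccccc4)cc(OCc4ccccc4)c3c2=O)c(OCc2ccccc2)c(CCC(C)(C)OCc2ccccc2)c1OC | intermediate
29 | 5,7-dihydroxy-3-[2-hydroxy-3-(3-hydroxy-3-methylbutyl)-4,5-dimethoxyphenyl]-4H-chromen-4-one | COc1cc(-c2coc3cc(O)cc(O)c3c2=O)c(O)c(CCC(C)(C)O)c1OC | target

Total step count: 13. Longest linear sequence: 9 steps (12 to 29, steps 5 to 13).

Steps most likely to fail

**Step 12 (the labelled step).**
- The aryl anion may be protonated before the acyl shift, so that the acid is merely O-arylated.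
- The phenoxide may be arylated by a second aryne before ring closure.
- The aryne may be used up by the methanol released.
- The fallback uses known chemistry, sets out from 19 and returns at 28. It builds ring C first and makes the C3–C1' bond last.
- Miyaura borylation of 19 (B2pin2, Pd(dppf)Cl2, KOAc, dioxane, 90 °C) should give 2-{2-(benzyloxy)-3-[3-(benzyloxy)-3-methylbutyl]-4,5-dimethoxyphenyl}-4,4,5,5-tetramethyl-1,3,2-dioxaborolane F1.
- In parallel, commercial 2,4,6-trihydroxyacetophenone is benzylated at the two hydroxyls that are not hydrogen-bonded to the ketone (BnBr, K2CO3, DMF). This gives 1-[2,4-bis(benzyloxy)-6-hydroxyphenyl]ethanone F2.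
- Condensation with DMF dimethyl acetal gives (E)-1-[2,4-bis(benzyloxy)-6-hydroxyphenyl]-3-(dimethylamino)prop-2-en-1-one F3.
- I2 in CHCl3 cyclises and iodinates it to 5,7-bis(benzyloxy)-3-iodo-4H-chromen-4-one F4.
- Suzuki–Miyaura coupling of F1 and F4 (Pd(dppf)Cl2, Na2CO3, DME/H2O, 80 °C) should give 28.

**Step 6.**
- Zerovalent palladium may re-ionise the tertiary aryl ether and erode the branched selectivity.
- The ether may also fragment with loss of isoprene when heated in step 7.
- The fallback sets out from 13 and returns at 16. It replaces the tertiary ether by a plain allyl ether and builds the prenyl terminus afterwards.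
- O-allylation (allyl bromide, K2CO3, acetone) gives 1-(allyloxy)-2-bromo-4,5-dimethoxybenzene F5.
- Claisen rearrangement in N,N-diethylaniline at 190 °C, again with only one free ortho carbon, gives 2-allyl-6-bromo-3,4-dimethoxyphenol F6.
- Cross-metathesis with excess 2-methylbut-2-ene (second-generation Grubbs catalyst, CH2Cl2, 40 °C) should give 16.

**Step 9.**
- The alkoxymercuration may reverse during the reduction.
- Acetate or adventitious water may compete with benzyl alcohol for the mercurinium ion.
- The fallback sets out from 17 and returns at 19. It separates oxygenation from protection and replaces the ionic addition by a radical one.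
- Mukaiyama hydration (Co(acac)2, PhSiH3, O2, THF, rt) gives 4-[2-(benzyloxy)-3-bromo-5,6-dimethoxyphenyl]-2-methylbutan-2-ol F7.
- Williamson benzylation of the tertiary alkoxide (NaH, BnBr, Bu4NI, DMF, rt to 50 °C) should give 19.

Further compounds
F1 | step 12 | 2-{2-(benzyloxy)-3-[3-(benzyloxy)-3-methylbutyl]-4,5-dimethoxyphenyl}-4,4,5,5-tetramethyl-1,3,2-dioxaborolane | COc1cc(B2OC(C)(C)C(C)(C)O2)c(OCc2ccccc2)c(CCC(C)(C)OCc2ccccc2)c1OC
F2 | step 12 | 1-[2,4-bis(benzyloxy)-6-hydroxyphenyl]ethanone | CC(=O)c1c(O)cc(OCc2ccccc2)cc1OCc1ccccc1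
F3 | step 12 | (E)-1-[2,4-bis(benzyloxy)-6-hydroxyphenyl]-3-(dimethylamino)prop-2-en-1-one | CN(C)/C=C/C(=O)c1c(O)cc(OCc2ccccc2)cc1OCc1ccccc1
F4 | step 12 | 5,7-bis(benzyloxy)-3-iodo-4H-chromen-4-one | O=c1c(I)coc2cc(OCc3ccccc3)cc(OCc3ccccc3)c12
F5 | step 6 | 1-(allyloxy)-2-bromo-4,5-dimethoxybenzene | C=CCOc1cc(OC)c(OC)cc1Br
F6 | step 6 | 2-allyl-6-bromo-3,4-dimethoxyphenol | COc1cc(Br)c(O)c(CC=C)c1OC
F7 | step 9 | 4-[2-(benzyloxy)-3-bromo-5,6-dimethoxyphenyl]-2-methylbutan-2-ol | COc1cc(Br)c(OCc2ccccc2)c(CCC(C)(C)O)c1OC
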